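## Retrosynthetic overview

1. The target is reached from its bis-pivalate by ester cleavage alone.
2. Both aryl–C(sp3) bonds are cut at once: a twofold nickel/photo-HAT α-oxy C–H arylation of (3S,4S)-3,4-dimethyltetrahydrofuran with two equivalents of 4-bromo-2,6-dimethoxyphenyl pivalate, the ring methyl groups steering both aryl groups trans.
3. The tetrahydrofuran ring is the only ring built and is closed before the coupling, by cyclodehydration of (2S,3S)-2,3-dimethylbutane-1,4-diol. The diol comes from the trans-dimethyl lactone, made by enolate methylation of (S)-β-methyl-γ-butyrolactone, itself from asymmetric hydrogenation of 4-methylfuran-2(5H)-one.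
4. The aryl bromide comes from resorcinol: O-methylation, ortho-lithiation/hydroxylation, para-bromination, pivaloylation.
5. Ring order: the arene ring is carried from resorcinol; the butenolide ring is opened by reduction and re-closed as the ether ring; the two aryl rings are attached last.

Assumption: Ru(OAc)2[(R)-BINAP] is taken as the catalyst antipode that gives the (S)-lactone 9; if the sense of induction is the reverse, the (S)-BINAP complex is used and nothing else changes.

## Route

Step 1
Reactants: 1 resorcinol (benzene-1,3-diol)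
Product: 2 1,3-dimethoxybenzene
Conditions: MeI (2.5 equiv), K2CO3 (3 equiv), acetone, reflux, 16 h
Reagents that add atoms: iodomethane, CI
Why: Williamson ether synthesis, in which both phenoxides formed by K2CO3 are O-methylated by SN2 on MeI; no stereocentre is involved.

Step 2
Reactants: 2 1,3-dimethoxybenzene
Product: 5 2,6-dimethoxyphenol, via (2,6-dimethoxyphenyl)lithium 3 (not isolated), via lithium trimethoxy(2,6-dimethoxyphenyl)borate 4 (not isolated)
Conditions: n-BuLi (1.1 equiv), THF, 0 °C → rt, 2 h; B(OMe)3 (1.5 equiv), −78 °C → rt; AcOH, then 30% aq. H2O2, 0 °C → rt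
Reagents that add atoms: hydrogen peroxide, OO (phenol oxygen of 5); n-butyllithium, [Li]CCCC (lithium of 3 and 4 only); trimethyl borate, COB(OC)OC (borate of 4 only)
Why: Directed ortho-metalation at the position flanked by the two methoxy groups, borate trapping, then oxidative boron-to-oxygen aryl migration (hydroxylation of an arylboron species); no stereocentre is involved.

Step 3
Reactants: 5 2,6-dimethoxyphenol
Product: 6 4-bromo-2,6-dimethoxyphenol
Conditions: NBS (1.0 equiv), NaH (1 mol %), CHCl3, −45 °C → rt
Reagents that add atoms: N-bromosuccinimide, O=C1CCC(=O)N1Br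
Why: Electrophilic aromatic bromination para to the free hydroxyl group, the strongest donor, with the trace of phenoxide directing NBS to C4; no stereocentre is involved.

Step 4
Reactants: 6 4-bromo-2,6-dimethoxyphenol
Product: 7 4-bromo-2,6-dimethoxyphenyl pivalate
Conditions: PivCl (1.2 equiv), Et3N (1.5 equiv), DMAP (5 mol %), CH2Cl2, 0 °C → rt
Reagents that add atoms: pivaloyl chloride, CC(C)(C)C(Cl)=O
Why: DMAP-catalysed O-acylation; the ester masks the oxidisable phenol, makes the arene less electron-rich for the nickel step and carries only strong C–H bonds.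

Step 5
Reactants: 8 4-methylfuran-2(5H)-one
Product: 9 (S)-4-methyldihydrofuran-2(3H)-one
Conditions: Ru(OAc)2[(R)-BINAP] (0.5 mol %), H2 (100 atm), CH2Cl2, 50 °C, 48 h
Reagents that add atoms: none
Why: Carbonyl-directed asymmetric hydrogenation of the trisubstituted butenolide alkene, in which the BINAP ligand selects the alkene face and so sets C4 as S.

Step 6
Reactants: 9 (S)-4-methyldihydrofuran-2(3H)-one
Product: 11 (3S,4S)-3,4-dimethyldihydrofuran-2(3H)-one, via lithium (S)-4-methyl-4,5-dihydrofuran-2-olate 10 (not isolated)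
Conditions: LiN(iPr)2 (1.05 equiv), THF, −78 °C, 45 min; MeI (1.5 equiv), −78 → −40 °C
Reagents that add atoms: iodomethane, CI; lithium diisopropylamide, [Li]N(C(C)C)C(C)C (lithium of 10 only)
Why: Lactone enolate alkylation, in which MeI approaches the planar enolate on the face anti to the C4 methyl group, giving the trans (3S) product.

Step 7
Reactants: 11 (3S,4S)-3,4-dimethyldihydrofuran-2(3H)-one
Product: 12 (2S,3S)-2,3-dimethylbutane-1,4-diol
Conditions: LiAlH4 (1.2 equiv), Et2O, 0 °C → rt; H2O quench
Reagents that add atoms: none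
Why: Hydride reduction of the lactone to the 1,4-diol, fast enough that the α-stereocentre is not enolised, so both centres are carried over unchanged.

Step 8
Reactants: 12 (2S,3S)-2,3-dimethylbutane-1,4-diol
Product: 13 (3S,4S)-3,4-dimethyltetrahydrofuran
Conditions: Amberlyst-15 (sulfonic acid resin, 5 wt %), neat, 130–140 °C, product distilled out with the water formed; dried over KOH, redistilled from CaH2
Reagents that add atoms: none
Why: Acid-catalysed cyclodehydration (intramolecular SN2 of one hydroxyl on the protonated primary carbinol, 5-exo-tet) closes the tetrahydrofuran ring; the stereocentres are not at reacting carbons and stay (3S,4S).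

Step 9
Reactants: 13 (3S,4S)-3,4-dimethyltetrahydrofuran (1.0 equiv); 7 4-bromo-2,6-dimethoxyphenyl pivalate (2.6 equiv, added in two portions)
Product: 15 (2S,3S,4S,5S)-2,5-bis[3,5-dimethoxy-4-(pivaloyloxy)phenyl]-3,4-dimethyltetrahydrofuran, via 2,6-dimethoxy-4-[(2S,3S,4S)-3,4-dimethyltetrahydrofuran-2-yl]phenyl pivalate 14 (not isolated)
Conditions: NiBr2(dme) (10 mol %), 4,4'-di-tert-butyl-2,2'-bipyridine (dtbbpy, 12 mol %), (Bu4N)4[W10O32] (2 mol %), K3PO4 (2.6 equiv), MeCN (0.3 M), 390 nm LEDs, 25 °C, 48 h
Reagents that add atoms: none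
Why: Proposed new method: a twofold α-oxy C(sp3)–H arylation with the ether as the limiting partner, in which photoexcited [W10O32]4− abstracts a hydridic O–CH2 hydrogen of 13 (polarity-matched and sterically favoured over the tertiary C–H bonds), the α-oxy radical is captured by ArNi(Br)(dtbbpy) formed by oxidative addition of 7 to zerovalent nickel, and reductive elimination from the trivalent nickel alkyl aryl species forms the C–C bond on the ring face anti to the neighbouring methyl group, so C2 becomes S (2,3-trans); the same cycle at the remaining O–CH2 of 14 (whose tertiary benzylic C–H gives a radical that nickel couples only slowly and that is returned by back hydrogen transfer) places the second aryl anti to both the C4 methyl and the C2 aryl, a matched case that gives the all-trans (2S,3S,4S,5S) isomer, which is also the thermodynamically preferred one; the closest known reaction type is the nickel/photo-HAT α-C–H arylation of simple cyclic ethers such as tetrahydrofuran with aryl halides, which is run with the ether in large excess, once per molecule and without a resident stereocontrol element.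

Step 10
Reactants: 15 (2S,3S,4S,5S)-2,5-bis[3,5-dimethoxy-4-(pivaloyloxy)phenyl]-3,4-dimethyltetrahydrofuran
Product: 16 (2S,3S,4S,5S)-2,5-bis(4-hydroxy-3,5-dimethoxyphenyl)-3,4-dimethyltetrahydrofuran (CNP0217414.3)
Conditions: NaOMe (4 equiv), MeOH/THF 2:1, 50 °C, under Ar; then AcOH; recrystallisation
Reagents that add atoms: none
Why: Transesterification (methanolysis) of the two aryl pivalates by methoxide with phenoxide as leaving group; no acid is present to ionise the benzylic ether carbons and the ring has no acidic C–H, so all four stereocentres are untouched.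

## Compound list

1 | resorcinol (benzene-1,3-diol) | Oc1cccc(O)c1 | starting material
2 | 1,3-dimethoxybenzene | COc1cccc(OC)c1 | intermediate
3 | (2,6-dimethoxyphenyl)lithium | [Li]c1c(OC)cccc1OC | intermediate
4 | lithium trimethoxy(2,6-dimethoxyphenyl)borate | [Li+].COc1cccc(OC)c1[B-](OC)(OC)OC | intermediate
5 | 2,6-dimethoxyphenol | COc1cccc(OC)c1O | intermediate
6 | 4-bromo-2,6-dimethoxyphenol | COc1cc(Br)cc(OC)c1O | intermediate
7 | 4-bromo-2,6-dimethoxyphenyl pivalate | COc1cc(Br)cc(OC)c1OC(=O)C(C)(C)C | intermediate
8 | 4-methylfuran-2(5H)-one | CC1=CC(=O)OC1 | starting material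
9 | (S)-4-methyldihydrofuran-2(3H)-one | O=C1OC[C@@H](C)C1 | intermediate
10 | lithium (S)-4-methyl-4,5-dihydrofuran-2-olate | [Li+].[O-]C1=C[C@H](C)CO1 | intermediate
11 | (3S,4S)-3,4-dimethyldihydrofuran-2(3H)-one | O=C1OC[C@@H](C)[C@@H]1C | intermediate
12 | (2S,3S)-2,3-dimethylbutane-1,4-diol | OC[C@@H](C)[C@@H](CO)C | intermediate
13 | (3S,4S)-3,4-dimethyltetrahydrofuran | C1OC[C@@H](C)[C@@H]1C | intermediate
14 | 2,6-dimethoxy-4-[(2S,3S,4S)-3,4-dimethyltetrahydrofuran-2-yl]phenyl pivalate | COc1cc([C@H]2OC[C@@H](C)[C@@H]2C)cc(OC)c1OC(=O)C(C)(C)C | intermediate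
15 | (2S,3S,4S,5S)-2,5-bis[3,5-dimethoxy-4-(pivaloyloxy)phenyl]-3,4-dimethyltetrahydrofuran | COc1cc([C@H]2O[C@H](c3cc(OC)c(OC(=O)C(C)(C)C)c(OC)c3)[C@@H](C)[C@@H]2C)cc(OC)c1OC(=O)C(C)(C)C | intermediate
16 | (2S,3S,4S,5S)-2,5-bis(4-hydroxy-3,5-dimethoxyphenyl)-3,4-dimethyltetrahydrofuran | COc1cc([C@H]2O[C@H](c3cc(OC)c(O)c(OC)c3)[C@@H](C)[C@@H]2C)cc(OC)c1O | target

## Step count and risks

Total step count: 10 (steps 1–4 aryl bromide, steps 5–8 ether core, steps 9–10 union and unmasking).
Longest linear sequence: 6 steps (1–4, 9, 10 or 5–8, 9, 10).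

**Step 9, the proposed double C–H arylation.** The ether is the limiting partner, so the second arylation may stall at 14. Bromide 7 may be lost to hydrodebromination, and hydrogen abstraction at the benzylic or methoxy C–H bonds may erode yield or selectivity. The fallback uses known chemistry only, sets out from 12 and 6, and comes back at 16. Phenol 6 is benzylated (BnBr, K2CO3, DMF) to 2-(benzyloxy)-5-bromo-1,3-dimethoxybenzene F1, which with Mg in THF gives [4-(benzyloxy)-3,5-dimethoxyphenyl]magnesium bromide F2. Diol 12 is oxidised with Dess–Martin periodinane (NaHCO3, CH2Cl2, 0 °C) to (2S,3S)-2,3-dimethylbutanedial F3, which is added at −78 °C to F2 (2.5 equiv). This gives (2S,3S)-1,4-bis[4-(benzyloxy)-3,5-dimethoxyphenyl]-2,3-dimethylbutane-1,4-diol F4 as a mixture of carbinol epimers. BF3·OEt2 (CH2Cl2, −20 → 0 °C) ionises the electron-rich benzylic alcohols and closes the ring reversibly, so all epimers converge on the all-trans (2S,3S,4S,5S)-2,5-bis[4-(benzyloxy)-3,5-dimethoxyphenyl]-3,4-dimethyltetrahydrofuran F5. Hydrogenolysis (H2 1 atm, Pd/C, EtOAc) then gives 16.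

**Step 3, para-bromination of 5.** Attack at C3, which is activated by both methoxy groups, and over-bromination can compete with attack at C4. The fallback replaces electrophilic substitution by sterically controlled C–H borylation; it sets out from 5 and comes back at 7. Phenol 5 is acylated first (PivCl, Et3N, DMAP) to 2,6-dimethoxyphenyl pivalate F6. Borylation with [Ir(cod)(OMe)]2 (1.5 mol %), dtbbpy (3 mol %) and B2pin2 in cyclohexane at 80 °C occurs at the only C–H without an ortho neighbour. This gives 2,6-dimethoxy-4-(4,4,5,5-tetramethyl-1,3,2-dioxaborolan-2-yl)phenyl pivalate F7, and CuBr2 (3 equiv) in MeOH/H2O at 80 °C converts the boronate into bromide 7.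

**Step 8, cyclodehydration to the volatile ether 13.** Acid at 130–140 °C may cause elimination or hydride-shift by-products, and the low-boiling product is easily lost. The fallback replaces acid catalysis by sulfonate activation and base-mediated Williamson closure; it sets out from 12 and comes back at 13. Diol 12 is mono-tosylated (TsCl 1.0 equiv, Bu2SnO 2 mol %, Et3N, CH2Cl2, 0 °C) to (2S,3S)-4-hydroxy-2,3-dimethylbutyl 4-methylbenzenesulfonate F8. NaH in tetraglyme (25 → 60 °C) closes the ring, and 13 is distilled directly out of the high-boiling solvent.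

## Further compounds

F1 | step 9 | 2-(benzyloxy)-5-bromo-1,3-dimethoxybenzene | COc1cc(Br)cc(OC)c1OCc1ccccc1
F2 | step 9 | [4-(benzyloxy)-3,5-dimethoxyphenyl]magnesium bromide | COc1cc([Mg]Br)cc(OC)c1OCc1ccccc1
F3 | step 9 | (2S,3S)-2,3-dimethylbutanedial | O=C[C@@H](C)[C@@H](C=O)C
F4 | step 9 | (2S,3S)-1,4-bis[4-(benzyloxy)-3,5-dimethoxyphenyl]-2,3-dimethylbutane-1,4-diol (mixture of C1/C4 epimers) | COc1cc(C(O)[C@@H](C)[C@H](C)C(O)c2cc(OC)c(OCc3ccccc3)c(OC)c2)cc(OC)c1OCc1ccccc1
F5 | step 9 | (2S,3S,4S,5S)-2,5-bis[4-(benzyloxy)-3,5-dimethoxyphenyl]-3,4-dimethyltetrahydrofuran | COc1cc([C@H]2O[C@H](c3cc(OC)c(OCc4ccccc4)c(OC)c3)[C@@H](C)[C@@H]2C)cc(OC)c1OCc1ccccc1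
F6 | step 3 | 2,6-dimethoxyphenyl pivalate | COc1cccc(OC)c1OC(=O)C(C)(C)C
F7 | step 3 | 2,6-dimethoxy-4-(4,4,5,5-tetramethyl-1,3,2-dioxaborolan-2-yl)phenyl pivalate | COc1cc(B2OC(C)(C)C(C)(C)O2)cc(OC)c1OC(=O)C(C)(C)C
F8 | step 8 | (2S,3S)-4-hydroxy-2,3-dimethylbutyl 4-methylbenzenesulfonate | OC[C@@H](C)[C@@H](COS(=O)(=O)c1ccc(C)cc1)C
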